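Q stood higher in the dawn run, at 76.9% after 40.0 min, than the 48.5% of the spring run, and the two recipes differ in E, 1.6 equiv against 1 equiv, and in L, 0.050 M against 0.068 M.

the same everywhere: D 5 mol% (in portions, 2)

| charge | L | E | Z | temperature | remark | time |
|---|---|---|---|---|---|---|
| spring | 0.068 M | 1 equiv | 1 equiv | 75 °C | run made earlier; portions every 6.0 min |  |
| midnight | 0.30 M | 1 equiv | 1 equiv | 95 °C | run made earlier; portions every 6.0 min |  |
| dawn | 0.050 M | 1.6 equiv | 1 equiv | 75 °C | run made earlier; portions every 6.0 min |  |
| Sunday's | 0.050 M | 1.00 equiv | 1.00 equiv | 80 °C | the portions of D follow each other after 6.0 min, the first at the start | 1.0 h |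
| Monday's | 0.050 M | 3.00 equiv | 0.330 equiv | 110 °C | the portions of D follow each other after 6.0 min, the first at the start | 1.0 h |
| Saturday's | 0.050 M | 1.00 equiv | 0.330 equiv | 80 °C | the portions of D follow each other after 6.0 min, the first at the start | 1.0 h |
| Wednesday's | 0.20 M | 1.00 equiv | 1.00 equiv | 100 °C | the portions of D follow each other after 6.0 min, the first at the start | 1.0 h |

| run | time / min | Q / % | L / % |
|---|---|---|---|
| spring | 8.00 | 45.5 | 54.0 |
| spring | 20.0 | 51.3 | 50.0 |
| spring | 40.0 | 48.5 | 50.6 |
| spring | 60.0 | 49.6 | 51.1 |
| midnight | 4.00 | 46.3 | 51.7 |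
| midnight | 10.0 | 47.0 | 52.1 |
| midnight | 20.0 | 46.5 | 53.6 |
| midnight | 30.0 | 46.2 | 53.2 |
| dawn | 8.00 | 56.8 | 43.6 |
| dawn | 20.0 | 73.7 | 24.3 |
| dawn | 40.0 | 76.9 | 21.1 |
| dawn | 60.0 | 76.0 | 19.6 |

(each reading ± 1 percentage point)

* the flasks put in order of amount of Q, in percent of the L charged, best first, at 1.0 h (Sunday's / Monday's / Saturday's / Wednesday's)
* the amount of Q, in percent of the L charged of the flask you put first, at 1.0 h
* the amount of Q, in percent of the L charged of the flask you put last, at 1.0 h

The spring and dawn readings hardly moved after 40.0 min, although L stayed at 51.1% and 19.6%, so I took E for the limiting reagent. But in the spring run 1 equiv of E gave 49.6% of Q. Two readings fitted: Q costing two E, or Z competing for E, and Z stood at 1 equiv in the three runs. I chose competition, since Z is a substrate, and assumed that L and Z fall at the same fractional pace.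

Then the fraction of L turned into Q is one simple ratio. Saturday's 75.2% is its cover, the equivalents of E over the equivalents of L and Z together. Under that assumption, a cover below one reads as the fraction of L made into Q.

The test came first. Dawn's cover is 80.0% against a reading of 76.9%. Spring and midnight have 50.0% against 49.6% and 46.2%, the midnight figure lying lower, at 95 °C and 0.30 M of L.

So I committed to Saturday's first near 75.2%, then Sunday's at 50.0%, and Wednesday's, with the same cover, slightly below it, as midnight was. Monday's cover is 226%, above one, which leaves a surplus of 1.67 equivalents of E. No run had held a surplus, and 110 °C is hotter than any of them. One number was therefore not enough, and I left Monday's place open.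

The forecast gave Sunday's > Wednesday's > Monday's > Saturday's, with 49% and 32% at the ends, holding that “0.33 equiv caps Q at about 33%”.

The flasks gave Saturday's > Sunday's > Wednesday's > Monday's: Saturday's 71.2%, a little under its cover of 75.2%, Sunday's 49.1%, Wednesday's 46.3% and Monday's 6.42%.

    E + Q → G (k = 0.162 L mol⁻¹ min⁻¹, Ea = 67.0 kJ mol⁻¹)
    L + E + D → D + Q (k = 2000 L² mol⁻² min⁻¹, Ea = 38.0 kJ mol⁻¹)
    2 Z → X (k = 0.157 L mol⁻¹ min⁻¹, Ea = 69.0 kJ mol⁻¹)
    Z + E + D → D + J (k = 2100 L² mol⁻² min⁻¹, Ea = 47.0 kJ mol⁻¹)
    (constants at 80 °C)

In Monday's flask, half of the turnover of L with E into Q up to 1.00 h was done by 0.781 min, but half of that of E with Q into G took 10.2 min, far longer. At 1.00 h Monday's flask held G at 93.6% of the L charged and E at 24.6% of its own charge, which counted as E comes to 1.67 equivalents against the surplus of 1.67 from a cover of 226%. The same flask as Monday's with 1.80 equiv of E had a cover of 135% and a surplus of 0.470 equivalents, and it ended with G at 42.1% and Q at 57.8%.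

The data stem from a simulated flask with constants of no real substance; the scatter is artificial.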